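**Plan**

- Retrosynthesis: the two phenolic O–Si bonds are cut first, then the C4–H bond (back to a C4 ketone), then O1–C2 and C5–C6 of the oxane ring in a single [4+2] step. This leaves a 3-arylpropanal and a 1-aryl-3-silyloxy diene, which go back to eugenol and dehydrozingerone.
- Enabling feature: in the oxane ring (O1, C2 aryl, C3, C4 oxygenated, C5, C6 arylethyl) the unit aryl–C2–C3–C4(O)–C5 is the carbon skeleton of dehydrozingerone, and O1=C6 with its arylethyl chain is the carbonyl group of the propanal.
- Forward: eugenol is silylated, hydroborated and oxidised to the aldehyde; dehydrozingerone is silylated at the phenol and then at the enol oxygen; the hetero-Diels–Alder reaction joins the halves and closes the only ring; enol ether hydrolysis, reduction and desilylation finish.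
- Stereochemistry: C6 (S) comes from catalyst control of the aldehyde face, C2 (S) from the endo transition state (2,6-cis), and C4 (R) from axial hydride addition to the chair ketone, which gives the all-cis, all-equatorial target.

Key step: step 6

Notation: TIPS = triisopropylsilyl, TES = triethylsilyl. Ring atoms are numbered O1, C2 (aryl), C3, C4, C5, C6 (arylethyl) throughout. CrCl(L) is the chloride complex of trivalent chromium with L, the doubly deprotonated Schiff base of 3-(1-adamantyl)-2-hydroxy-5-methylbenzaldehyde and (1R,2S)-1-amino-2-indanol.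

Assumption: this antipode of CrCl(L) is taken to direct the diene to the Re face of the aldehyde, the face that leads to 6S; the mirror-image ligand is made in the same way should the sense prove to be the reverse.

Phenol protection: the phenols are carried as TIPS ethers so that the final deprotection uses fluoride and no hydrogenolysis conditions ever meet the benzylic C2–O1 bond.

**Route**

Step 1
Reactants: 1 eugenol
Product: 2 (4-allyl-2-methoxyphenoxy)triisopropylsilane
Conditions: TIPSCl (1.2 equiv), imidazole (2.5 equiv), DMF, rt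
Reagents that add atoms: triisopropylsilyl chloride, CC(C)[Si](Cl)(C(C)C)C(C)C
Why: Silyl ether formation from a phenol and a silyl chloride with imidazole (nucleophilic catalysis through the N-silylimidazolium ion) is routine, and the aryl TIPS ether is picked because it should withstand basic peroxide, dilute acid and borohydride yet leave with fluoride.

Step 2
Reactants: 2 (4-allyl-2-methoxyphenoxy)triisopropylsilane
Product: 4 3-[3-methoxy-4-(triisopropylsilyloxy)phenyl]propan-1-ol, via B-alkyl-9-BBN borane 3 (not isolated)
Conditions: 9-BBN (0.5 M in THF, 1.3 equiv), 0 °C → rt; then 3 M aq. NaOH, 30% H2O2, 0 °C → rt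
Reagents that add atoms: hydrogen peroxide, OO (oxygen of the new hydroxyl); 9-borabicyclo[3.3.1]nonane, B1C2CCCC1CCC2 (boron and bicycle of 3, lost again on oxidation)
Why: Hydroboration–oxidation: the bulky dialkylborane puts boron on the terminal carbon of the allyl group for steric reasons and hydroperoxide then oxidises the C–B bond with retention, which should give the primary alcohol while the arene and the hindered aryl silyl ether stay untouched.

Step 3
Reactants: 4 3-[3-methoxy-4-(triisopropylsilyloxy)phenyl]propan-1-ol
Product: 5 3-[3-methoxy-4-(triisopropylsilyloxy)phenyl]propanal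
Conditions: DMP (1.2 equiv), CH2Cl2, 0 °C → rt
Reagents that add atoms: none
Why: Dess–Martin oxidation takes the primary alcohol to the aldehyde under neutral, water-free conditions without over-oxidation, and the sensitive aldehyde is to be used at once in step 6.

Step 4
Reactants: 6 dehydrozingerone
Product: 7 (E)-4-[3-methoxy-4-(triisopropylsilyloxy)phenyl]but-3-en-2-one
Conditions: TIPSCl (1.2 equiv), imidazole (2.5 equiv), DMF, rt
Reagents that add atoms: triisopropylsilyl chloride, CC(C)[Si](Cl)(C(C)C)C(C)C
Why: The same imidazole-mediated phenol silylation as in step 1 applies, the enone being inert to both reagents.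

Step 5
Reactants: 7 (E)-4-[3-methoxy-4-(triisopropylsilyloxy)phenyl]but-3-en-2-one
Product: 8 (E)-1-[3-methoxy-4-(triisopropylsilyloxy)phenyl]-3-(triethylsilyloxy)buta-1,3-diene
Conditions: Et3SiOTf (1.2 equiv), Et3N (2.0 equiv), Et2O, 0 °C; pentane/aq. NaHCO3 work-up, used without chromatography
Reagents that add atoms: triethylsilyl trifluoromethanesulfonate, CC[Si](CC)(CC)OS(=O)(=O)C(F)(F)F
Why: Soft enolisation with a silyl triflate and a tertiary amine (silyl enol ether formation) can give only one cross-conjugated silyloxy diene, because the methyl group is the sole enolisable position of 7, and it leaves the E styrene double bond as it is.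

Step 6
Reactants: 5 3-[3-methoxy-4-(triisopropylsilyloxy)phenyl]propanal; 8 (E)-1-[3-methoxy-4-(triisopropylsilyloxy)phenyl]-3-(triethylsilyloxy)buta-1,3-diene
Product: 9 (2S,6S)-2-[3-methoxy-4-(triisopropylsilyloxy)phenyl]-6-{2-[3-methoxy-4-(triisopropylsilyloxy)phenyl]ethyl}-4-(triethylsilyloxy)-5,6-dihydro-2H-pyran
Conditions: CrCl(L) (10 mol %; L as defined above), 8 (1.5 equiv), powdered 4 Å MS, t-BuOMe (about 2 M in 5), rt; flash chromatography on Et3N-deactivated silica
Reagents that add atoms: none
Why: The trivalent chromium centre of CrCl(L) binds the aldehyde oxygen anti to the chain, and the diene adds in a concerted, asynchronous endo [4+2] cycloaddition in which the enol-ether CH2 terminus bonds to the carbonyl carbon (C5–C6) slightly ahead of O1–C2 formation at the aryl-bearing terminus. The closest known reaction type is the hetero-Diels–Alder reaction of unbranched aliphatic aldehydes with mono-oxygenated 2-silyloxy dienes under this class of tridentate Schiff-base chromium catalysts, applied here to a diene whose oxygen-bonding terminus carries an aryl group. The oxane ring closes by the cycloaddition itself, both new bonds forming in one six-membered pericyclic event. C6 is set by the catalyst, which should expose the Re face of the bound aldehyde (6S), and C2 is set by the endo transition state, which with the E diene places aryl and arylethyl cis (2S). The step needs regio-, endo- and face selectivity: the first follows from the polarity of the silyloxy diene and the aldehyde, the second from the catalyst sitting anti to the chain, and the third from the ligand, while the modest nucleophilicity of the styrenyl diene is met by high concentration, an excess of 8 and molecular sieves.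

Step 7
Reactants: 9 (2S,6S)-2-[3-methoxy-4-(triisopropylsilyloxy)phenyl]-6-{2-[3-methoxy-4-(triisopropylsilyloxy)phenyl]ethyl}-4-(triethylsilyloxy)-5,6-dihydro-2H-pyran
Product: 10 (2S,6S)-2-[3-methoxy-4-(triisopropylsilyloxy)phenyl]-6-{2-[3-methoxy-4-(triisopropylsilyloxy)phenyl]ethyl}oxan-4-one
Conditions: TFA (0.1 equiv), wet CH2Cl2, 0 °C, 15 min; aq. NaHCO3
Reagents that add atoms: none
Why: Acid-catalysed hydrolysis of a silyl enol ether, by protonation at C3 and loss of silicon to water, is much faster than any cleavage of the hindered aryl silyl ethers, and the short, cold exposure is meant to keep the β-alkoxy ketone from opening by retro-oxa-Michael elimination, with C2 and C6 already in the stable cis (diequatorial) arrangement.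

Step 8
Reactants: 10 (2S,6S)-2-[3-methoxy-4-(triisopropylsilyloxy)phenyl]-6-{2-[3-methoxy-4-(triisopropylsilyloxy)phenyl]ethyl}oxan-4-one
Product: 11 (2S,4R,6S)-2-[3-methoxy-4-(triisopropylsilyloxy)phenyl]-6-{2-[3-methoxy-4-(triisopropylsilyloxy)phenyl]ethyl}oxan-4-ol
Conditions: NaBH4 (1.5 equiv), MeOH/THF 1:1, −78 → −40 °C; aq. NH4Cl
Reagents that add atoms: none
Why: Substrate-controlled borohydride reduction: in the chair with both C2 and C6 substituents equatorial the small hydride should approach along the axial trajectory, so that the new hydroxyl at C4 ends up equatorial and cis to both substituents (4R).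

Step 9
Reactants: 11 (2S,4R,6S)-2-[3-methoxy-4-(triisopropylsilyloxy)phenyl]-6-{2-[3-methoxy-4-(triisopropylsilyloxy)phenyl]ethyl}oxan-4-ol
Product: 12 (2S,4R,6S)-2-(4-hydroxy-3-methoxyphenyl)-6-[2-(4-hydroxy-3-methoxyphenyl)ethyl]oxan-4-ol
Conditions: Bu4NF (2.5 equiv), AcOH (2.5 equiv), THF, 0 °C → rt
Reagents that add atoms: none
Why: Fluoride-induced desilylation, driven by the strong Si–F bond, should free both phenols, and the acetic acid buffer keeps them protonated so that no phenoxide can open the ring at the benzylic C2–O1 bond.

**Compound list**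

1 | eugenol (4-allyl-2-methoxyphenol) | COc1cc(CC=C)ccc1O | starting material
2 | (4-allyl-2-methoxyphenoxy)triisopropylsilane | COc1cc(CC=C)ccc1O[Si](C(C)C)(C(C)C)C(C)C | intermediate
3 | 9-{3-[3-methoxy-4-(triisopropylsilyloxy)phenyl]propyl}-9-borabicyclo[3.3.1]nonane | COc1cc(CCCB2C3CCCC2CCC3)ccc1O[Si](C(C)C)(C(C)C)C(C)C | intermediate
4 | 3-[3-methoxy-4-(triisopropylsilyloxy)phenyl]propan-1-ol | COc1cc(CCCO)ccc1O[Si](C(C)C)(C(C)C)C(C)C | intermediate
5 | 3-[3-methoxy-4-(triisopropylsilyloxy)phenyl]propanal | COc1cc(CCC=O)ccc1O[Si](C(C)C)(C(C)C)C(C)C | intermediate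
6 | dehydrozingerone, (E)-4-(4-hydroxy-3-methoxyphenyl)but-3-en-2-one | COc1cc(/C=C/C(C)=O)ccc1O | starting material
7 | (E)-4-[3-methoxy-4-(triisopropylsilyloxy)phenyl]but-3-en-2-one | COc1cc(/C=C/C(C)=O)ccc1O[Si](C(C)C)(C(C)C)C(C)C | intermediate
8 | (E)-1-[3-methoxy-4-(triisopropylsilyloxy)phenyl]-3-(triethylsilyloxy)buta-1,3-diene | COc1cc(/C=C/C(=C)O[Si](CC)(CC)CC)ccc1O[Si](C(C)C)(C(C)C)C(C)C | intermediate
9 | (2S,6S)-2-[3-methoxy-4-(triisopropylsilyloxy)phenyl]-6-{2-[3-methoxy-4-(triisopropylsilyloxy)phenyl]ethyl}-4-(triethylsilyloxy)-5,6-dihydro-2H-pyran | COc1cc(CC[C@H]2CC(O[Si](CC)(CC)CC)=C[C@@H](c3ccc(O[Si](C(C)C)(C(C)C)C(C)C)c(OC)c3)O2)ccc1O[Si](C(C)C)(C(C)C)C(C)C | intermediate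
10 | (2S,6S)-2-[3-methoxy-4-(triisopropylsilyloxy)phenyl]-6-{2-[3-methoxy-4-(triisopropylsilyloxy)phenyl]ethyl}oxan-4-one | COc1cc(CC[C@H]2CC(=O)C[C@@H](c3ccc(O[Si](C(C)C)(C(C)C)C(C)C)c(OC)c3)O2)ccc1O[Si](C(C)C)(C(C)C)C(C)C | intermediate
11 | (2S,4R,6S)-2-[3-methoxy-4-(triisopropylsilyloxy)phenyl]-6-{2-[3-methoxy-4-(triisopropylsilyloxy)phenyl]ethyl}oxan-4-ol | COc1cc(CC[C@H]2C[C@@H](O)C[C@@H](c3ccc(O[Si](C(C)C)(C(C)C)C(C)C)c(OC)c3)O2)ccc1O[Si](C(C)C)(C(C)C)C(C)C | intermediate
12 | (2S,4R,6S)-2-(4-hydroxy-3-methoxyphenyl)-6-[2-(4-hydroxy-3-methoxyphenyl)ethyl]oxan-4-ol | COc1cc(CC[C@H]2C[C@@H](O)C[C@@H](c3ccc(O)c(OC)c3)O2)ccc1O | target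

**Count and risks**

Total step count: 9. Longest linear sequence: 7 steps (steps 1, 2, 3, 6, 7, 8, 9 from eugenol); the dehydrozingerone arm is 6 steps.

Step 6. The cycloaddition may be too slow with the aryl-conjugated diene, so that hydrolysis of the enol ether or an open-chain Mukaiyama-type addition competes, or face selection by the catalyst may be incomplete. A first remedy inside the same step is the more Lewis-acidic Cr(L)SbF6. The fallback replaces the cycloaddition by an aldol addition followed by ring closure through oxa-Michael addition, and sets out from enone 7 and aldehyde 5. Enone 7 is enolised with (−)-Ipc2BCl and Et3N in Et2O at 0 °C, and the boron enolate is added to 5 at −78 °C. This is a boron aldol under reagent control; the (−)-antipode is the one expected to reach the Re face of 5. It should give (1E,5S)-5-hydroxy-1,7-bis[3-methoxy-4-(triisopropylsilyloxy)phenyl]hept-1-en-3-one F1. Camphorsulfonic acid in CH2Cl2 at rt then closes O1–C2 by 6-endo oxa-Michael addition under thermodynamic control, which places the aryl group equatorial and cis to the chain. The sequence comes back to the route at ketone 10.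

Step 7. Ring integrity may be lost under acid, either by retro-oxa-Michael opening of the β-alkoxy ketone or by ionisation of the electron-rich benzylic C2–O1 bond, with erosion of the 2,6-cis relationship. The fallback removes all silyl groups with buffered fluoride before the reduction, and sets out from 9. Bu4NF/AcOH in THF at 0 °C cleaves the enol ether and both aryl ethers near neutral pH, the enolate being protonated at C3, to give (2S,6S)-2-(4-hydroxy-3-methoxyphenyl)-6-[2-(4-hydroxy-3-methoxyphenyl)ethyl]oxan-4-one F2. NaBH4 in MeOH at −78 °C then reduces F2 in the same axial sense. The sequence comes back to the route at the target 12, so that steps 8 and 9 fall away.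

Step 8. Hydride delivery may show insufficient facial selectivity, leaving a mixture of C4 epimers that is hard to separate. The fallback makes the axial alcohol on purpose and then inverts it, and sets out from 10. The bulky LiBH(s-Bu)3 in THF at −78 °C attacks from the equatorial side and should give the axial alcohol (2S,4S,6S)-2-[3-methoxy-4-(triisopropylsilyloxy)phenyl]-6-{2-[3-methoxy-4-(triisopropylsilyloxy)phenyl]ethyl}oxan-4-ol F3. Mitsunobu inversion with 4-nitrobenzoic acid, PPh3 and DIAD in THF gives the equatorial ester (2S,4R,6S)-2-[3-methoxy-4-(triisopropylsilyloxy)phenyl]-6-{2-[3-methoxy-4-(triisopropylsilyloxy)phenyl]ethyl}oxan-4-yl 4-nitrobenzoate F4. K2CO3 in MeOH at 0 °C removes the ester, and the sequence comes back to the route at alcohol 11. Any partial loss of an aryl silyl group in that last operation is of no consequence, since step 9 removes both.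

**Further compounds**

F1 | step 6 | (1E,5S)-5-hydroxy-1,7-bis[3-methoxy-4-(triisopropylsilyloxy)phenyl]hept-1-en-3-one | COc1cc(CC[C@H](O)CC(=O)/C=C/c2ccc(O[Si](C(C)C)(C(C)C)C(C)C)c(OC)c2)ccc1O[Si](C(C)C)(C(C)C)C(C)C
F2 | step 7 | (2S,6S)-2-(4-hydroxy-3-methoxyphenyl)-6-[2-(4-hydroxy-3-methoxyphenyl)ethyl]oxan-4-one | COc1cc(CC[C@H]2CC(=O)C[C@@H](c3ccc(O)c(OC)c3)O2)ccc1O
F3 | step 8 | (2S,4S,6S)-2-[3-methoxy-4-(triisopropylsilyloxy)phenyl]-6-{2-[3-methoxy-4-(triisopropylsilyloxy)phenyl]ethyl}oxan-4-ol | COc1cc(CC[C@H]2C[C@H](O)C[C@@H](c3ccc(O[Si](C(C)C)(C(C)C)C(C)C)c(OC)c3)O2)ccc1O[Si](C(C)C)(C(C)C)C(C)C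
F4 | step 8 | (2S,4R,6S)-2-[3-methoxy-4-(triisopropylsilyloxy)phenyl]-6-{2-[3-methoxy-4-(triisopropylsilyloxy)phenyl]ethyl}oxan-4-yl 4-nitrobenzoate | COc1cc(CC[C@H]2C[C@@H](OC(=O)c3ccc(cc3)[N+](=O)[O-])C[C@@H](c4ccc(O[Si](C(C)C)(C(C)C)C(C)C)c(OC)c4)O2)ccc1O[Si](C(C)C)(C(C)C)C(C)C
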